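**Plan**

1. Numbering is that of the briarane skeleton: ring A = cyclohexane C1, C10, C11, C12, C13, C14 (C15 on C1, C20 on C11); ring B = ten-membered ring C1–C10; ring C = lactone C7, C8, C17, C19, O; β = the face of ring A that carries C15.
2. Retrosynthetic cuts, in order: C5=C6 (ring-closing metathesis), C8–C17 with the lactone (intramolecular Reformatsky), C7–C8 (alkoxyallylboration), C2–C3 (Grignard), C11–C20 (MeMgBr), and last C1–C10 together with C11–C12.
3. Enabling feature: ring A carries oxygen on C14 and C11 (1,4) and its quaternary C1 lies between the oxygenated carbons C14 and C2. Ring A is therefore a latent 2-acyl-2-methylcyclohexane-1,4-dione, the product type of a Michael/Michael (formal [4+2]) union of a γ,δ-unsaturated β-keto ester (C12=C13–C14(=O)–C1–C2) with a nitroalkene (C10=C11) acting as a ketene equivalent.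
4. Forward order: ring A (step 4), C11 carbinol, C2 side chain, C7–C9 segment, ring C, and ring B last.
5. Stereochemistry: C9 is bought (D-glyceraldehyde); C10 and C1 arise in the key step; C11, C2 and C14 are relayed from ring A by substrate control; C7 comes from an Ipc2B reagent; C8 and C17 follow from C7; the 5Z alkene is enforced by ring B.

Key step: step 4

Remark: C14 is carried through compounds 10 to 13 as an epimer mixture on purpose, because step 9 re-oxidises it; its final configuration is set in step 11.

**Route**

Step 1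
Reactants: 1 (R)-2,2-dimethyl-1,3-dioxolane-4-carbaldehyde
Product: 3 (4S)-2,2-dimethyl-4-[(E)-2-nitrovinyl]-1,3-dioxolane, via nitro aldol 2 (not isolated)
Conditions: MeNO2, Et3N (cat.), 0 °C to rt; then MsCl, Et3N, CH2Cl2, 0 °C
Reagents that add atoms: nitromethane, C[N+](=O)[O-]
Why: A Henry reaction followed by mesylation and E1cB elimination should give the conjugated (E)-nitroalkene and leave the bought C9 stereocentre untouched.

Step 2
Reactants: 4 tert-butyl propanoate; 5 acrolein
Product: 6 tert-butyl 3-hydroxy-2-methylpent-4-enoate (diastereomer mixture)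
Conditions: LDA, THF, −78 °C; then 5; aq. NH4Cl
Reagents that add atoms: none
Why: The lithium ester enolate should add 1,2 to acrolein at −78 °C (aldol addition), and both new stereocentres are lost later (C14 is oxidised in step 3, C1 is enolised in step 4), so no control is needed.

Step 3
Reactants: 6 tert-butyl 3-hydroxy-2-methylpent-4-enoate
Product: 7 tert-butyl 2-methyl-3-oxopent-4-enoate
Conditions: Dess–Martin periodinane, NaHCO3, CH2Cl2, 0 °C; crude product used at once
Reagents that add atoms: none
Why: Dess–Martin oxidation of the allylic alcohol should give the Nazarov-type vinyl β-keto ester under buffered, non-basic conditions that do not trigger its Michael polymerisation.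

Step 4
Reactants: 7 tert-butyl 2-methyl-3-oxopent-4-enoate; 3 (4S)-2,2-dimethyl-4-[(E)-2-nitrovinyl]-1,3-dioxolane
Product: 9 ring A nitro keto ester (C1: β-CH3 and α-CO2tBu; C14 ketone; C10: β-(4S)-2,2-dimethyl-1,3-dioxolan-4-yl; C11: α-NO2), via Michael adduct 8 (not isolated)
Conditions: 1-[3,5-bis(trifluoromethyl)phenyl]-3-[(1S,2S)-2-(dimethylamino)cyclohexyl]thiourea (10 mol%), toluene, −20 °C, 7 added slowly; then 1,1,3,3-tetramethylguanidine (20 mol%), 0 °C
Reagents that add atoms: none
Why: The amine of the bifunctional thiourea deprotonates β-keto ester 7 while the thiourea binds the nitro group of 3, C1 adds to C10 to give 8, and after the guanidine is added the nitronate carbon C11 adds to the vinyl ketone terminus C12, so that both ring A bonds form in one flask. The closest known reaction type is the thiourea-catalysed Michael/Michael (formal [4+2]) annulation of γ,δ-unsaturated β-keto esters with nitroalkenes to 4-nitrocyclohexanones. Ring A, the only ring formed, closes by a 6-endo-trig conjugate addition of the nitronate. C10 is set by the (S,S)-catalyst, which should act here in the same sense as Felkin–Anh attack anti to the C9–O bond of the dioxolane; C1 is set in the open transition state, in which the nitro-bearing C11 lies over the hydrogen-bonded dicarbonyl unit and the dioxolanyl group lies next to the slim acryloyl arm and anti to the bulky tert-butyl ester, so that C15 ends cis to C9; C11 settles as the equatorial nitro epimer and is erased in step 6. The step needs the enolate to choose the nitroalkene over the vinyl ketone of a second molecule of 7 and needs the C1/C10 pair as one diastereomer: the far higher electrophilicity of the nitroalkene with slow addition of 7 secures the first, the tert-butyl ester together with the matched catalyst is meant to secure the second, and regiochemistry is fixed because only C1 is acidic and only C12 is within reach of C11.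

Step 5
Reactants: 9 ring A nitro keto ester
Product: 10 C14 alcohol of 9 (C14 epimer mixture)
Conditions: NaBH4, MeOH, −40 °C
Reagents that add atoms: none
Why: Borohydride reduction should take the C14 ketone chemoselectively (nitro group and tert-butyl ester are inert), which removes the β-keto ester so that the base of step 6 cannot reopen ring A by retro-Michael cleavage of C1–C10.

Step 6
Reactants: 10 C14 alcohol of 9
Product: 11 C11 ketone (C14–OH epimers; ester and dioxolane unchanged)
Conditions: NaOMe, MeOH, 0 °C; then O3, CH2Cl2–MeOH, −78 °C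
Reagents that add atoms: ozone, [O-][O+]=O
Why: A Nef reaction by ozonolysis of the sodium nitronate should turn C11 into the ketone, and C10, now epimerisable, should keep its equatorial C9 substituent trans to C2, which is the thermodynamic arrangement.

Step 7
Reactants: 11 C11 ketone
Product: 12 C11 tertiary alcohol (11β-OH; 11α-CH3 = C20; C14–OH epimers)
Conditions: MeMgBr (4 equiv), CeCl3, THF, −78 °C
Reagents that add atoms: methylmagnesium bromide, C[Mg]Br
Why: Organocerium 1,2-addition (enolisation suppressed) should occur from the equatorial side because the axial C15 methyl group, 1,3 to C11, blocks axial attack, which gives the 11α-methyl/11β-hydroxy centre of the target.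

Step 8
Reactants: 12 C11 tertiary alcohol
Product: 13 triol (CH2OH = C2 on C1; C14–OH epimers; 11β-OH)
Conditions: LiAlH4, THF, 0 °C to reflux
Reagents that add atoms: none
Why: Hydride reduction of the hindered tert-butyl ester on the quaternary C1 should give the primary C2 alcohol without touching the acetonide.

Step 9
Reactants: 13 triol
Product: 14 keto aldehyde (C2 aldehyde on C1; C14 ketone; 11β-OH)
Conditions: Dess–Martin periodinane (3 equiv), NaHCO3, CH2Cl2, rt
Reagents that add atoms: none
Why: A double Dess–Martin oxidation should convert the primary alcohol into the C2 aldehyde and both C14 epimers into one ketone, the tertiary C11 hydroxyl being inert and C1 being non-enolisable.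

Step 10
Reactants: 14 keto aldehyde
Product: 15 (2S)-β-hydroxy ketone (C2 carries OH and the 3-methylbut-3-enyl chain; C14 ketone)
Conditions: CH2=C(CH3)CH2CH2MgBr (2.5 equiv), MgBr2·OEt2, Et2O–CH2Cl2, −78 °C
Reagents that add atoms: (3-methylbut-3-en-1-yl)magnesium bromide, CC(=C)CC[Mg]Br
Why: Grignard addition should be chemoselective for the aldehyde over the neopentyl C14 ketone and should follow Cram chelate control, in which magnesium bridges O2 and O14 and the reagent enters from the chelate face that carries the small axial C15 methyl rather than the C10 ring carbon, which gives 2S.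

Step 11
Reactants: 15 (2S)-β-hydroxy ketone
Product: 16 (2S)-2-acetate with 14α-OH
Conditions: SmI2 (0.3 equiv), CH3CHO (10 equiv), THF, −10 °C
Reagents that add atoms: acetaldehyde, CC=O
Why: The Evans–Tishchenko reduction should deliver hydride from the samarium-bound acetaldehyde hemiacetal on O2 to C14 within a six-membered transition state, giving the 1,3-anti relationship (14α-OH) and at the same time placing the acetate on O2.

Step 12
Reactants: 16 (2S)-2-acetate with 14α-OH
Product: 17 14-O-TBS ether of 16
Conditions: TBSOTf, 2,6-lutidine, CH2Cl2, −78 to 0 °C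
Reagents that add atoms: tert-butyldimethylsilyl trifluoromethanesulfonate, CC(C)(C)[Si](C)(C)OS(=O)(=O)C(F)(F)F
Why: Silyl triflate silylation should protect the secondary C14 hydroxyl for the coming oxidations, the tertiary C11 hydroxyl (1,3-diaxial to C15) being far slower.

Step 13
Reactants: 17 14-O-TBS ether
Product: 18 8,9-diol (acetonide removed)
Conditions: AcOH–H2O (4:1), 40 °C
Reagents that add atoms: none
Why: Mild aqueous acid should hydrolyse the terminal acetonide while the hindered secondary TBS ether and the acetate survive.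

Step 14
Reactants: 18 8,9-diol
Product: 20 8-O-triethylsilyl 9-O-acetate, via mono-TES ether 19 (not isolated)
Conditions: TESCl (1.1 equiv), imidazole, CH2Cl2, −20 °C; then Ac2O, DMAP, pyridine, rt
Reagents that add atoms: chlorotriethylsilane, CC[Si](Cl)(CC)CC; acetic anhydride, CC(=O)OC(C)=O
Why: Primary-selective silylation followed by DMAP-catalysed acetylation in the same flask should install the C9 acetate of the target and leave C8 masked, while the tertiary hydroxyl does not acylate.

Step 15
Reactants: 20 8-O-triethylsilyl 9-O-acetate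
Product: 21 C8 aldehyde (9-acetate)
Conditions: (COCl)2, DMSO, CH2Cl2, −78 to −40 °C; then i-Pr2NEt, −78 to 0 °C
Reagents that add atoms: none
Why: Under Swern conditions the primary triethylsilyl ether should be cleaved and oxidised directly to the aldehyde while the secondary TBS ether persists, and the low temperature with a hindered amine should keep the α-acetoxy centre C9 intact.

Step 16
Reactants: 21 C8 aldehyde
Product: 22 allylation product (7S-OMOM; C8–OH; 7,8-syn and 8,9-anti; terminal vinyl on C7)
Conditions: allyl methoxymethyl ether, s-BuLi, THF, −78 °C; (+)-Ipc2BOMe; BF3·OEt2; then 21, −78 °C; pH 7 buffer, H2O2, 0 °C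
Reagents that add atoms: B-[(Z)-3-(methoxymethoxy)allyl]diisopinocampheylborane, made in the flask from allyl methoxymethyl ether (C=CCOCOC), COCO/C=C\CB([C@H]1C[C@H]2C[C@@H]([C@@H]1C)C2(C)C)[C@H]1C[C@H]2C[C@@H]([C@@H]1C)C2(C)C
Why: Asymmetric γ-alkoxyallylboration (Brown type) through a chair transition state should give the 7,8-syn product from the (Z)-reagent, and the Ipc groups derived from (−)-α-pinene should direct attack to the Re face of the aldehyde (the same face as Felkin–Anh attack anti to the C9 acetoxy group), which sets 7S.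

Step 17
Reactants: 22 allylation product
Product: 23 C8 ketone (7S-OMOM; 9-acetate)
Conditions: Dess–Martin periodinane, NaHCO3, CH2Cl2, 0 °C
Reagents that add atoms: none
Why: Dess–Martin oxidation should turn the C8 carbinol, whose configuration is not needed, into the ketone under buffered conditions that do not epimerise C7 or C9.

Step 18
Reactants: 23 C8 ketone
Product: 24 (7S)-7-hydroxy-8-ketone
Conditions: ZnBr2, n-PrSH, CH2Cl2, 0 °C, 10 min
Reagents that add atoms: none
Why: Thiol-assisted Lewis acid cleavage of the methoxymethyl ether should free the C7 hydroxyl within minutes without loss of the TBS ether or the acetates.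

Step 19
Reactants: 24 (7S)-7-hydroxy-8-ketone
Product: 25 7-O-(2-bromopropanoyl) ester (bromide epimers)
Conditions: 2-bromopropanoyl bromide, pyridine, CH2Cl2, −20 °C
Reagents that add atoms: 2-bromopropanoyl bromide, CC(Br)C(Br)=O
Why: Acylation with the acid bromide should occur only at the secondary C7 hydroxyl, the tertiary C11 hydroxyl being hindered, and the bromide epimers converge in step 20.

Step 20
Reactants: 25 7-O-(2-bromopropanoyl) ester
Product: 26 lactone (ring C closed; 7S; 8S with 8-OH; 17R; vinyl on C7)
Conditions: SmI2 (2.2 equiv, added slowly), THF, −78 °C; aq. NH4Cl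
Reagents that add atoms: none
Why: In this SmI2-mediated intramolecular Reformatsky reaction the C–Br reduction at −78 °C should outrun ketyl formation, and the trivalent samarium enolate should add to the C8 ketone through a five-membered chelated transition state that keeps the large C9 substituent trans to the C7 vinyl group (8S), with the C17 methyl trans to C9 as the thermodynamic, epimerisable arrangement (17R).

Step 21
Reactants: 26 lactone
Product: 27 14-O-TBS derivative of the target (ring B closed; 5Z)
Conditions: second-generation Hoveyda–Grubbs catalyst (15 mol%), toluene (0.5 mM), 80 °C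
Reagents that add atoms: none
Why: Ring-closing metathesis should start at the monosubstituted C6 alkene and close onto the 1,1-disubstituted C5 alkene with loss of ethylene at high dilution, and the ten-membered ring should enforce the Z geometry of the trisubstituted C5=C6 bond.

Step 22
Reactants: 27 14-O-TBS derivative of the target
Product: 28 target
Conditions: HF·pyridine, pyridine, THF, 0 °C to rt
Reagents that add atoms: none
Why: Fluoride-mediated desilylation under buffered acidic conditions should free the C14 hydroxyl without acetate migration or lactone opening and give the target.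

**Compound list**

1 | (R)-2,2-dimethyl-1,3-dioxolane-4-carbaldehyde (2,3-O-isopropylidene-D-glyceraldehyde) | CC1(C)OC[C@@H](O1)C=O | starting material
2 | 1-[(4R)-2,2-dimethyl-1,3-dioxolan-4-yl]-2-nitroethanol (carbinol epimers) | CC1(C)OC[C@@H](O1)C(O)C[N+](=O)[O-] | intermediate
3 | (4S)-2,2-dimethyl-4-[(E)-2-nitrovinyl]-1,3-dioxolane | CC1(C)OC[C@@H](O1)/C=C/[N+](=O)[O-] | intermediate
4 | tert-butyl propanoate | CCC(=O)OC(C)(C)C | starting material
5 | acrolein | C=CC=O | starting material
6 | tert-butyl 3-hydroxy-2-methylpent-4-enoate (diastereomer mixture) | C=CC(O)C(C)C(=O)OC(C)(C)C | intermediate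
7 | tert-butyl 2-methyl-3-oxopent-4-enoate (racemic) | C=CC(=O)C(C)C(=O)OC(C)(C)C | intermediate
8 | acyclic Michael adduct: tert-butyl 2-acryloyl-2-methyl-4-nitro-3-[(4S)-2,2-dimethyl-1,3-dioxolan-4-yl]butanoate, C1 and C10 configured as in 9 | CC1(C)OC[C@@H](O1)[C@@H](C[N+](=O)[O-])[C@](C(=O)OC(C)(C)C)(C)C(=O)C=C | intermediate
9 | ring A nitro keto ester: C1 with β-CH3 (C15) and α-CO2tBu (C2); C14 ketone; C10 with β-(4S)-dioxolanyl (C9, C8); C11 with α-NO2 | CC1(C)OC[C@@H](O1)[C@@H]2[C@](C(=O)OC(C)(C)C)(C)C(=O)CC[C@H]2[N+](=O)[O-] | intermediate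
10 | C14 alcohol of 9 (C14 epimers) | CC1(C)OC[C@@H](O1)[C@@H]2[C@](C(=O)OC(C)(C)C)(C)C(O)CC[C@H]2[N+](=O)[O-] | intermediate
11 | C11 ketone, C14–OH epimers | CC1(C)OC[C@@H](O1)[C@@H]2[C@](C(=O)OC(C)(C)C)(C)C(O)CCC2=O | intermediate
12 | C11 tertiary alcohol: 11β-OH, 11α-CH3 (C20); C14–OH epimers | CC1(C)OC[C@@H](O1)[C@@H]2[C@](C(=O)OC(C)(C)C)(C)C(O)CC[C@]2(C)O | intermediate
13 | triol: C2 as CH2OH on C1; C14–OH epimers; 11β-OH | CC1(C)OC[C@@H](O1)[C@@H]2[C@](CO)(C)C(O)CC[C@]2(C)O | intermediate
14 | keto aldehyde: C2 aldehyde on C1; C14 ketone; 11β-OH | CC1(C)OC[C@@H](O1)[C@@H]2[C@](C=O)(C)C(=O)CC[C@]2(C)O | intermediate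
15 | (2S)-β-hydroxy ketone: 2-OH, 3-methylbut-3-enyl chain on C2; C14 ketone | CC1(C)OC[C@@H](O1)[C@@H]2[C@]([C@@H](O)CCC(C)=C)(C)C(=O)CC[C@]2(C)O | intermediate
16 | (2S)-2-acetate, 14α-OH | CC1(C)OC[C@@H](O1)[C@@H]2[C@]([C@@H](OC(C)=O)CCC(C)=C)(C)[C@@H](O)CC[C@]2(C)O | intermediate
17 | 14α-OTBS ether of 16 | CC1(C)OC[C@@H](O1)[C@@H]2[C@]([C@@H](OC(C)=O)CCC(C)=C)(C)[C@@H](O[Si](C)(C)C(C)(C)C)CC[C@]2(C)O | intermediate
18 | (9S)-8,9-diol | OC[C@@H](O)[C@@H]2[C@]([C@@H](OC(C)=O)CCC(C)=C)(C)[C@@H](O[Si](C)(C)C(C)(C)C)CC[C@]2(C)O | intermediate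
19 | 8-O-triethylsilyl ether of 18 | CC[Si](CC)(CC)OC[C@@H](O)[C@@H]2[C@]([C@@H](OC(C)=O)CCC(C)=C)(C)[C@@H](O[Si](C)(C)C(C)(C)C)CC[C@]2(C)O | intermediate
20 | 8-O-triethylsilyl 9-O-acetate | CC[Si](CC)(CC)OC[C@@H](OC(C)=O)[C@@H]2[C@]([C@@H](OC(C)=O)CCC(C)=C)(C)[C@@H](O[Si](C)(C)C(C)(C)C)CC[C@]2(C)O | intermediate
21 | C8 aldehyde, (9S)-9-acetate | O=C[C@@H](OC(C)=O)[C@@H]2[C@]([C@@H](OC(C)=O)CCC(C)=C)(C)[C@@H](O[Si](C)(C)C(C)(C)C)CC[C@]2(C)O | intermediate
22 | allylation product: (7S)-7-OMOM, 8-OH (7,8-syn; 8,9-anti), vinyl on C7 | C=C[C@H](OCOC)[C@@H](O)[C@@H](OC(C)=O)[C@@H]2[C@]([C@@H](OC(C)=O)CCC(C)=C)(C)[C@@H](O[Si](C)(C)C(C)(C)C)CC[C@]2(C)O | intermediate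
23 | C8 ketone, (7S)-7-OMOM | C=C[C@H](OCOC)C(=O)[C@@H](OC(C)=O)[C@@H]2[C@]([C@@H](OC(C)=O)CCC(C)=C)(C)[C@@H](O[Si](C)(C)C(C)(C)C)CC[C@]2(C)O | intermediate
24 | (7S)-7-hydroxy-8-ketone | C=C[C@H](O)C(=O)[C@@H](OC(C)=O)[C@@H]2[C@]([C@@H](OC(C)=O)CCC(C)=C)(C)[C@@H](O[Si](C)(C)C(C)(C)C)CC[C@]2(C)O | intermediate
25 | 7-O-(2-bromopropanoyl) ester of 24 (bromide epimers) | C=C[C@H](OC(=O)C(C)Br)C(=O)[C@@H](OC(C)=O)[C@@H]2[C@]([C@@H](OC(C)=O)CCC(C)=C)(C)[C@@H](O[Si](C)(C)C(C)(C)C)CC[C@]2(C)O | intermediate
26 | lactone (ring C): 7S, 8S (8-OH), 17R; vinyl on C7, trans to C9 | C=C[C@@H]1OC(=O)[C@H](C)[C@@]1(O)[C@@H](OC(C)=O)[C@@H]2[C@]([C@@H](OC(C)=O)CCC(C)=C)(C)[C@@H](O[Si](C)(C)C(C)(C)C)CC[C@]2(C)O | intermediate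
27 | 14-O-TBS derivative of the target | CC(=O)O[C@H]1CC/C(C)=C\[C@@H]2OC(=O)[C@H](C)[C@@]2(O)[C@@H](OC(C)=O)[C@@H]2[C@]1(C)[C@@H](O[Si](C)(C)C(C)(C)C)CC[C@]2(C)O | intermediate
28 | target | CC(=O)O[C@H]1CC/C(C)=C\[C@@H]2OC(=O)[C@H](C)[C@@]2(O)[C@@H](OC(C)=O)[C@@H]2[C@]1(C)[C@@H](O)CC[C@]2(C)O | target

**Step count and risks**

Total steps: 22. Longest linear sequence: 21 steps (4 to 28, steps 2 to 22).

The three steps most likely to fail:

Step 4. The enolate may add through the other face of C1 (ester cis to C9), or 7 may oligomerise by Michael addition to its own vinyl ketone before it meets 3. The fallback sets out from 7 and comes back at 9, and moves the event from the ionic cascade to a pericyclic one. Silylation of 7 (TBSOTf, Et3N, CH2Cl2, −78 °C) should give tert-butyl (2Z)-3-[(tert-butyldimethylsilyl)oxy]-2-methylpenta-2,4-dienoate F1, in which the ester is cis to the silyloxy group and so sits on the outside of the diene. A thermal or high-pressure Diels–Alder reaction with 3 (toluene, 80 °C, or CH2Cl2, 10 kbar), through the nitro-endo transition state and on the nitroalkene face anti to the C9–O bond, should form the same two bonds and give the silyl enol ether cycloadduct F2 with the ester trans to C9. TBAF buffered with AcOH (THF, 0 °C) should then unveil the C14 ketone and return 9.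

Step 21. The trans-fused lactone may hold C6 too far from C5, so that oligomerisation outruns closure of the ten-membered ring. The fallback sets out from 23 and comes back at 27, and inverts the order of ring construction so that ring B is closed on the conformationally free ketone before ring C exists. Ring-closing metathesis of 23 (second-generation Hoveyda–Grubbs catalyst, toluene, 80 °C, high dilution) should give the ten-membered keto MOM ether F3. ZnBr2 with n-PrSH should free the C7 hydroxyl to give the ten-membered α-hydroxy ketone F4, and 2-bromopropanoyl bromide with pyridine should give the bromo ester F5. SmI2 (THF, −78 °C) should then close the lactone across the existing ring, where the preference of ring B for a trans fusion at C7/C8 is expected to set C8, to give 27.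

Step 20. Electron transfer to the C8 ketone may compete with C–Br reduction and expel one of the flanking acyloxy groups, or the enolate may add to the wrong face of C8. The fallback sets out from 23 and comes back at 26, and replaces the reductive intramolecular closure by an intermolecular addition followed by lactonisation. A zinc Reformatsky reaction of 23 with methyl 2-bromopropanoate (activated Zn, THF, 0 °C), guided by a Cram chelate between the C8 carbonyl and the C7 MOM oxygen so that the nucleophile enters anti to the vinyl group, should give the β-hydroxy methyl ester F6. ZnBr2 with n-PrSH followed by PPTS (CH2Cl2) should remove the MOM group and close the lactone to 26, with DBU equilibration of C17 if needed.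

Further compounds

F1 | step 4 | tert-butyl (2Z)-3-[(tert-butyldimethylsilyl)oxy]-2-methylpenta-2,4-dienoate | C=C/C(O[Si](C)(C)C(C)(C)C)=C(\C)C(=O)OC(C)(C)C
F2 | step 4 | silyl enol ether cycloadduct (C13=C14 tert-butyldimethylsilyl enol ether of 9) | CC1(C)OC[C@@H](O1)[C@@H]2[C@](C(=O)OC(C)(C)C)(C)C(O[Si](C)(C)C(C)(C)C)=CC[C@H]2[N+](=O)[O-]
F3 | step 21 | ten-membered keto MOM ether (ring B closed, 5Z; C8 ketone; 7S-OMOM) | CC(=O)O[C@H]1CC/C(C)=C\[C@H](OCOC)C(=O)[C@@H](OC(C)=O)[C@@H]2[C@]1(C)[C@@H](O[Si](C)(C)C(C)(C)C)CC[C@]2(C)O
F4 | step 21 | ten-membered α-hydroxy ketone (7S-OH; C8 ketone) | CC(=O)O[C@H]1CC/C(C)=C\[C@H](O)C(=O)[C@@H](OC(C)=O)[C@@H]2[C@]1(C)[C@@H](O[Si](C)(C)C(C)(C)C)CC[C@]2(C)O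
F5 | step 21 | 7-O-(2-bromopropanoyl) ester of F4 (bromide epimers) | CC(=O)O[C@H]1CC/C(C)=C\[C@H](OC(=O)C(C)Br)C(=O)[C@@H](OC(C)=O)[C@@H]2[C@]1(C)[C@@H](O[Si](C)(C)C(C)(C)C)CC[C@]2(C)O
F6 | step 20 | β-hydroxy methyl ester from 23 (C8 tertiary alcohol bearing CH(CH3)CO2CH3; 7S-OMOM; C17 epimers) | C=C[C@H](OCOC)[C@@](O)(C(C)C(=O)OC)[C@@H](OC(C)=O)[C@@H]2[C@]([C@@H](OC(C)=O)CCC(C)=C)(C)[C@@H](O[Si](C)(C)C(C)(C)C)CC[C@]2(C)O
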